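**Retrosynthetic overview**
1. Target 22 ⇐ 21 by one fluoride deprotection; 21 ⇐ dienone 20 by hydroxyl-directed hydrogenation of C5=C6, which sets C6 trans to the C7–OH.
2. 20 ⇐ phenol 18 by the key C7–O bond formation: a catalytic enantioselective ortho-hydroxylative dearomatisation (new step, sets C7).
3. 18 ⇐ alkynyl salicylaldehyde 16 by silver-catalysed 6-endo cyclisation and hydride capture; the pyran is the only ring made, and the carbocycle is a purchased benzene ring that is dearomatised afterwards.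
4. 16 ⇐ iodide 15 + enyne ester 8 (Sonogashira); 15 ⇐ phenol 13 + acid 5 (regioselective ester C–O bond).
5. 13 ⇐ aldehyde 9 (ortho-iodination, demethylation); 5 ⇐ phenol 1 (mono-demethylation, silylation, ortho-lithiation/CO2); 8 ⇐ acid 6 (esterification, ethynylation).

Assumption: the target is taken exactly as the SMILES given, i.e. the (6R,7S) isomer with the 6-aroyloxy and 7-hydroxy groups trans. The iodoarene precatalyst of step 11, 2-iodo-N1,N3-bis[1-(naphthalen-1-yl)ethyl]benzene-1,3-dicarboxamide (CC(NC(=O)c1cccc(C(=O)NC(C)c2cccc3ccccc23)c1I)c1cccc2ccccc12), is made separately from 2-iodoisophthalic acid and enantiopure 1-(naphthalen-1-yl)ethylamine and is not counted. The enantiomer that gives the required sense of induction is chosen by trial.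

Abbreviations: TBS = tert-butyldimethylsilyl; TMSE = 2-(trimethylsilyl)ethyl.

**Route**

Step 1
Reactants: 1 2,6-dimethoxy-4-methylphenol
Product: 2 3-methoxy-5-methylbenzene-1,2-diol
Conditions: AlCl3 (1.1 equiv), pyridine (4.4 equiv), CH2Cl2, reflux, 24 h; then 2 M HCl
Reagents that add atoms: none
Why: Chelation-directed Lewis-acid ether cleavage (AlCl3–pyridine demethylation of a 2-methoxyphenol), in which the aluminium phenoxide activates only an adjacent methoxy group, the two are equivalent, and the aluminium catecholate formed resists loss of the second methyl.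

Step 2
Reactants: 2 3-methoxy-5-methylbenzene-1,2-diol
Product: 3 1,2-bis(TBS-oxy)-3-methoxy-5-methylbenzene
Conditions: TBSCl (2.4 equiv), imidazole (5 equiv), DMF, 23 °C
Reagents that add atoms: tert-butyldimethylsilyl chloride, CC(C)(C)[Si](C)(C)Cl
Why: Imidazole-promoted silyl ether formation masks the catechol as fluoride-labile ethers that tolerate the later organolithium, acylation, oxidation and hydrogenation conditions and leave the methoxy group as the only directing group.

Step 3
Reactants: 3 1,2-bis(TBS-oxy)-3-methoxy-5-methylbenzene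
Product: 5 3,4-bis(TBS-oxy)-2-methoxy-6-methylbenzoic acid, via aryllithium 4 (not isolated)
Conditions: s-BuLi (1.3 equiv), TMEDA (1.3 equiv), THF, −78 °C, 2 h; CO2 (gas), −78 → 0 °C; cold 0.5 M HCl
Reagents that add atoms: carbon dioxide, O=C=O
Why: Directed ortho-metalation followed by carboxylation, in which the methoxy group is the only coordinating director, its single free ortho position (between OMe and CH3) is lithiated while the bulky, weakly coordinating silyloxy groups shield the other ring hydrogen, and CO2 traps the aryllithium.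

Step 4
Reactants: 6 (2E)-3-iodoprop-2-enoic acid
Product: 7 2-(trimethylsilyl)ethyl (2E)-3-iodoprop-2-enoate
Conditions: 2-(trimethylsilyl)ethanol (1.2 equiv), DCC (1.1 equiv), DMAP (5 mol%), CH2Cl2, 0 → 23 °C
Reagents that add atoms: 2-(trimethylsilyl)ethanol, C[Si](C)(C)CCO
Why: Steglich esterification (carbodiimide activation with DMAP acyl transfer) leaves the vinyl iodide untouched and retains the E geometry.

Step 5
Reactants: 7 2-(trimethylsilyl)ethyl (2E)-3-iodoprop-2-enoate
Product: 8 2-(trimethylsilyl)ethyl (2E)-pent-2-en-4-ynoate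
Conditions: HC≡CMgBr (1.5 equiv, 0.5 M in THF), ZnBr2 (1.5 equiv), THF, 0 °C; then 7, Pd(PPh3)4 (3 mol%), 0 → 23 °C
Reagents that add atoms: ethynylmagnesium bromide, C#C[Mg]Br
Why: Negishi cross-coupling of a vinyl iodide with ethynylzinc bromide installs the terminal alkyne directly, with retention of the E alkene geometry and tolerance of the ester.

Step 6
Reactants: 9 2,4-dimethoxy-3-methylbenzaldehyde
Product: 12 6-iodo-2,4-dimethoxy-3-methylbenzaldehyde, via lithium amino alkoxide 10 (not isolated), via ortho-lithiated amino alkoxide 11 (not isolated)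
Conditions: LiN(Me)CH2CH2NMe2 (1.1 equiv, from the amine and n-BuLi), THF, −20 °C; n-BuLi (3 equiv), −20 °C, 3 h; I2 (4 equiv), −78 → 0 °C; H2O, aq. Na2S2O3
Reagents that add atoms: iodine, II
Why: Directed ortho-metalation of a benzaldehyde through its in situ α-amino alkoxide, whose chelating diamine arm steers n-BuLi to the only free position ortho to the masked formyl group, followed by iodine quench and hydrolytic release of the aldehyde.

Step 7
Reactants: 12 6-iodo-2,4-dimethoxy-3-methylbenzaldehyde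
Product: 13 2,4-dihydroxy-6-iodo-3-methylbenzaldehyde
Conditions: BBr3 (3 equiv), CH2Cl2, −78 → 23 °C; H2O
Reagents that add atoms: none
Why: Lewis-acid cleavage of aryl methyl ethers with BBr3 frees both phenols while the aryl iodide and the aldehyde are inert.

Step 8
Reactants: 5 3,4-bis(TBS-oxy)-2-methoxy-6-methylbenzoic acid; 13 2,4-dihydroxy-6-iodo-3-methylbenzaldehyde
Product: 15 4-formyl-3-hydroxy-5-iodo-2-methylphenyl 3,4-bis(TBS-oxy)-2-methoxy-6-methylbenzoate, via acid chloride 14 (not isolated)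
Conditions: 5, (COCl)2 (1.5 equiv), DMF (cat.), CH2Cl2, 0 → 23 °C, evaporate; then 13 (1.0 equiv), Et3N (1.2 equiv), DMAP (10 mol%), CH2Cl2, −20 → 0 °C
Reagents that add atoms: none
Why: Acylation of a phenol by an acid chloride, selective for the 4-OH (para to the formyl group, more acidic and not hydrogen-bonded) because the 2-OH stays locked in its hydrogen bond to the aldehyde, the di-ortho-substituted acid 5 being activated as 14 to overcome its hindrance.

Step 9
Reactants: 15 4-formyl-3-hydroxy-5-iodo-2-methylphenyl 3,4-bis(TBS-oxy)-2-methoxy-6-methylbenzoate; 8 2-(trimethylsilyl)ethyl (2E)-pent-2-en-4-ynoate (1.3 equiv)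
Product: 16 4-formyl-3-hydroxy-2-methyl-5-[(3E)-5-oxo-5-[2-(trimethylsilyl)ethoxy]pent-3-en-1-yn-1-yl]phenyl 3,4-bis(TBS-oxy)-2-methoxy-6-methylbenzoate
Conditions: PdCl2(PPh3)2 (3 mol%), CuI (5 mol%), Et3N (3 equiv), THF, 23 °C, argon
Reagents that add atoms: none
Why: Sonogashira coupling, fast at room temperature for an iodide ortho to a formyl group, with the hindered benzoate, the silyl ethers and the hydrogen-bonded phenol untouched and the tertiary amine unable to add to the enynoate.

Step 10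
Reactants: 16 (alkynyl salicylaldehyde from step 9)
Product: 18 8-hydroxy-7-methyl-3-[(1E)-3-oxo-3-[2-(trimethylsilyl)ethoxy]prop-1-en-1-yl]-1H-isochromen-6-yl 3,4-bis(TBS-oxy)-2-methoxy-6-methylbenzoate, via isochromenylium trifluoroacetate 17 (not isolated)
Conditions: AgOSO2CF3 (5 mol%), CF3CO2H (2 equiv), ClCH2CH2Cl, 23 °C, 30 min, dark; then Hantzsch ester (diethyl 2,6-dimethyl-1,4-dihydropyridine-3,5-dicarboxylate, 1.3 equiv), 0 → 23 °C; aq. NaHCO3
Reagents that add atoms: none
Why: Silver-catalysed 6-endo-dig carbonyl–alkyne cycloisomerisation gives the aromatic isochromenylium ion 17, which takes up hydride at C1 from the Hantzsch ester (transfer hydrogenation of an oxocarbenium ion) and so closes the pyran ring with C1 at the CH2 level.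

Step 11
Reactants: 18 (isochromenol from step 10)
Product: 20 (7S)-7-hydroxy-7-methyl-8-oxo-3-[(1E)-3-oxo-3-[2-(trimethylsilyl)ethoxy]prop-1-en-1-yl]-7,8-dihydro-1H-isochromen-6-yl 3,4-bis(TBS-oxy)-2-methoxy-6-methylbenzoate, via aryloxy iodane 19 (not isolated)
Conditions: 2-iodo-N1,N3-bis[1-(naphthalen-1-yl)ethyl]benzene-1,3-dicarboxamide (10 mol%, enantiomer selected for the (7S)-quinol), KHSO5 (1.5 equiv, as powdered 2KHSO5·KHSO4·K2SO4), nBu4NHSO4 (10 mol%), Na2SO4, EtOAc, 0 °C; aq. Na2S2O3/NaHCO3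
Reagents that add atoms: potassium peroxymonosulfate, [K+].[O-]S(=O)(=O)OO
Why: Proposed new method: KHSO5 oxidises the C2-symmetric iodoarene to a chiral iodyl arene (pentavalent iodine, held pseudocyclic by the two amide carbonyls), phenol 18 exchanges onto iodine to give 19, and the iodine-bound oxygen is then delivered intramolecularly to the ortho carbon C7 (flanked by the two oxygen substituents and leading to a dienone stabilised as a vinylogous ester by the ring oxygen) with reduction to trivalent iodine, the two chiral amide arms blocking one face of the aryl plane so that the C7–O bond and the (7S) centre are formed together, after which hydrolysis releases 20 and KHSO5 re-oxidises the iodine; the closest known reactions are the stoichiometric hydroxylative phenol dearomatisation with (chiral) iodyl arenes and the achiral 2-iodobenzenesulfonate/KHSO5-catalysed ortho-oxygenation of phenols, whereas a catalytic, highly enantioselective version on a ring-fused resorcinol monoester has not been shown.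

Step 12
Reactants: 20 (quinol from step 11)
Product: 21 (6R,7S)-7-hydroxy-7-methyl-8-oxo-3-[(1E)-3-oxo-3-[2-(trimethylsilyl)ethoxy]prop-1-en-1-yl]-5,6,7,8-tetrahydro-1H-isochromen-6-yl 3,4-bis(TBS-oxy)-2-methoxy-6-methylbenzoate
Conditions: [Ir(cod)(PCy3)(py)]PF6 (5 mol%), H2 (1 atm), CH2Cl2, 0 °C, 1 h, monitored closely
Reagents that add atoms: none
Why: Hydroxyl-directed homogeneous hydrogenation, in which the tertiary C7–OH binds the cationic iridium centre and H2 is delivered to the adjacent C5=C6 enol-ester double bond on the hydroxyl face, so that H-6 is cis and the aroyloxy group trans to the hydroxyl (6R), while the tetrasubstituted enone, the trisubstituted dienol ether and the remote electron-poor acrylate lack the directing contact and react more slowly.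

Step 13
Reactants: 21 (protected target from step 12)
Product: 22 (2E)-3-[(6R,7S)-6-(3,4-dihydroxy-2-methoxy-6-methylbenzoyl)oxy-7-hydroxy-7-methyl-8-oxo-5,6,7,8-tetrahydro-1H-isochromen-3-yl]prop-2-enoic acid
Conditions: nBu4NF (4 equiv), AcOH (4 equiv), THF, 0 → 23 °C, argon; pH 4 buffer
Reagents that add atoms: none
Why: Fluoride-mediated desilylation cleaves both aryl silyl ethers and fragments the 2-(trimethylsilyl)ethyl ester (β-elimination to ethene) in one operation, the acetic acid buffer suppressing base-induced loss of the 6-aroyloxy group and leaving both stereocentres (C7 quaternary, C6 not α to a carbonyl) untouched.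

**Compound list**

1 | 2,6-dimethoxy-4-methylphenol | COc1cc(C)cc(OC)c1O | starting material
2 | 3-methoxy-5-methylbenzene-1,2-diol | COc1cc(C)cc(O)c1O | intermediate
3 | 1,2-bis(TBS-oxy)-3-methoxy-5-methylbenzene | COc1cc(C)cc(O[Si](C)(C)C(C)(C)C)c1O[Si](C)(C)C(C)(C)C | intermediate
4 | [3,4-bis(TBS-oxy)-2-methoxy-6-methylphenyl]lithium | COc1c([Li])c(C)cc(O[Si](C)(C)C(C)(C)C)c1O[Si](C)(C)C(C)(C)C | intermediate (not isolated)
5 | 3,4-bis(TBS-oxy)-2-methoxy-6-methylbenzoic acid | COc1c(O[Si](C)(C)C(C)(C)C)c(O[Si](C)(C)C(C)(C)C)cc(C)c1C(=O)O | intermediate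
6 | (2E)-3-iodoprop-2-enoic acid | OC(=O)/C=C/I | starting material
7 | 2-(trimethylsilyl)ethyl (2E)-3-iodoprop-2-enoate | C[Si](C)(C)CCOC(=O)/C=C/I | intermediate
8 | 2-(trimethylsilyl)ethyl (2E)-pent-2-en-4-ynoate | C[Si](C)(C)CCOC(=O)/C=C/C#C | intermediate
9 | 2,4-dimethoxy-3-methylbenzaldehyde | COc1ccc(C=O)c(OC)c1C | starting material
10 | lithium (2,4-dimethoxy-3-methylphenyl){[2-(dimethylamino)ethyl](methyl)amino}methanolate | COc1ccc(C(O[Li])N(C)CCN(C)C)c(OC)c1C | intermediate (not isolated)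
11 | 6-lithio derivative of 10 | COc1cc([Li])c(C(O[Li])N(C)CCN(C)C)c(OC)c1C | intermediate (not isolated)
12 | 6-iodo-2,4-dimethoxy-3-methylbenzaldehyde | COc1cc(I)c(C=O)c(OC)c1C | intermediate
13 | 2,4-dihydroxy-6-iodo-3-methylbenzaldehyde | Cc1c(O)cc(I)c(C=O)c1O | intermediate
14 | 3,4-bis(TBS-oxy)-2-methoxy-6-methylbenzoyl chloride | COc1c(O[Si](C)(C)C(C)(C)C)c(O[Si](C)(C)C(C)(C)C)cc(C)c1C(=O)Cl | intermediate (not isolated)
15 | 4-formyl-3-hydroxy-5-iodo-2-methylphenyl 3,4-bis(TBS-oxy)-2-methoxy-6-methylbenzoate | COc1c(O[Si](C)(C)C(C)(C)C)c(O[Si](C)(C)C(C)(C)C)cc(C)c1C(=O)Oc1cc(I)c(C=O)c(O)c1C | intermediate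
16 | 4-formyl-3-hydroxy-2-methyl-5-[(3E)-5-oxo-5-[2-(trimethylsilyl)ethoxy]pent-3-en-1-yn-1-yl]phenyl 3,4-bis(TBS-oxy)-2-methoxy-6-methylbenzoate | COc1c(O[Si](C)(C)C(C)(C)C)c(O[Si](C)(C)C(C)(C)C)cc(C)c1C(=O)Oc1cc(C#C/C=C/C(=O)OCC[Si](C)(C)C)c(C=O)c(O)c1C | intermediate
17 | 6-[3,4-bis(TBS-oxy)-2-methoxy-6-methylbenzoyl]oxy-8-hydroxy-7-methyl-3-[(1E)-3-oxo-3-[2-(trimethylsilyl)ethoxy]prop-1-en-1-yl]isochromenylium trifluoroacetate | COc1c(O[Si](C)(C)C(C)(C)C)c(O[Si](C)(C)C(C)(C)C)cc(C)c1C(=O)Oc1cc2cc(/C=C/C(=O)OCC[Si](C)(C)C)[o+]cc2c(O)c1C.[O-]C(=O)C(F)(F)F | intermediate (not isolated)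
18 | 8-hydroxy-7-methyl-3-[(1E)-3-oxo-3-[2-(trimethylsilyl)ethoxy]prop-1-en-1-yl]-1H-isochromen-6-yl 3,4-bis(TBS-oxy)-2-methoxy-6-methylbenzoate | COc1c(O[Si](C)(C)C(C)(C)C)c(O[Si](C)(C)C(C)(C)C)cc(C)c1C(=O)Oc1cc2C=C(/C=C/C(=O)OCC[Si](C)(C)C)OCc2c(O)c1C | intermediate
19 | aryloxy(hydroxy)oxo-iodane (pentavalent iodine) formed from 18 through O8 and the oxidised catalyst (catalyst stereochemistry not shown here or in the overview) | CC(NC(=O)c1cccc(C(=O)NC(C)c2cccc3ccccc23)c1I(=O)(O)Oc1c(C)c(OC(=O)c2c(C)cc(O[Si](C)(C)C(C)(C)C)c(O[Si](C)(C)C(C)(C)C)c2OC)cc2C=C(/C=C/C(=O)OCC[Si](C)(C)C)OCc12)c1cccc2ccccc12 | intermediate (not isolated)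
20 | (7S)-7-hydroxy-7-methyl-8-oxo-3-[(1E)-3-oxo-3-[2-(trimethylsilyl)ethoxy]prop-1-en-1-yl]-7,8-dihydro-1H-isochromen-6-yl 3,4-bis(TBS-oxy)-2-methoxy-6-methylbenzoate | COc1c(O[Si](C)(C)C(C)(C)C)c(O[Si](C)(C)C(C)(C)C)cc(C)c1C(=O)OC1=CC2=C(COC(/C=C/C(=O)OCC[Si](C)(C)C)=C2)C(=O)[C@@]1(C)O | intermediate
21 | (6R,7S)-7-hydroxy-7-methyl-8-oxo-3-[(1E)-3-oxo-3-[2-(trimethylsilyl)ethoxy]prop-1-en-1-yl]-5,6,7,8-tetrahydro-1H-isochromen-6-yl 3,4-bis(TBS-oxy)-2-methoxy-6-methylbenzoate | COc1c(O[Si](C)(C)C(C)(C)C)c(O[Si](C)(C)C(C)(C)C)cc(C)c1C(=O)O[C@@H]1CC2=C(COC(/C=C/C(=O)OCC[Si](C)(C)C)=C2)C(=O)[C@@]1(C)O | intermediate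
22 | (2E)-3-[(6R,7S)-6-(3,4-dihydroxy-2-methoxy-6-methylbenzoyl)oxy-7-hydroxy-7-methyl-8-oxo-5,6,7,8-tetrahydro-1H-isochromen-3-yl]prop-2-enoic acid | COc1c(O)c(O)cc(C)c1C(=O)O[C@@H]1CC2=C(COC(/C=C/C(=O)O)=C2)C(=O)[C@@]1(C)O | target

**Step count**
Total steps: 13.
Longest linear sequence: 9 steps (1 → 2 → 3 → 5 → 15 → 16 → 18 → 20 → 21 → 22; steps 1, 2, 3, 8, 9, 10, 11, 12, 13).

**Three steps most likely to fail**

Step 10 (cyclisation and hydride capture). The electron-poor enyne could favour 5-exo closure, and the enol ether could be reduced further under acid and hydride. The fallback sets out from 16 and comes back at 18. The aldehyde of 16 is first reduced with NaBH4 (MeOH–THF, −20 °C) to the benzylic alcohol F1. F1 is then cyclised by the known gold-catalysed 6-endo-dig hydroalkoxylation of 2-alkynylbenzyl alcohols (AuCl(PPh3)/AgOSO2CF3, CH2Cl2, 23 °C). The ring C–O bond is then made by an alcohol instead of a carbonyl oxygen, and the product never meets a hydride donor.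

Step 11 (the proposed new step). The risks are low enantioselectivity, oxygen transfer to C8a instead of C7, and oxidation of the dienol ether or the C1 methylene. The fallback uses known chemistry, sets out from 18 and comes back at 20. Stoichiometric racemic ortho-hydroxylative dearomatisation with stabilised 2-iodoxybenzoic acid (a pentavalent-iodine reagent; THF, 23 °C, aqueous work-up) gives the racemic quinol, that is 20 together with its (7R)-enantiomer F2. Preparative chiral-phase supercritical-fluid chromatography then supplies 20. The stereocentre is obtained by resolution instead of catalysis, at the cost of half the material.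

Step 12 (directed hydrogenation). The acrylate double bond may be reduced along with C5=C6, or the conjugated system may slow the catalyst. The fallback sets out from 15 and comes back at 22, and it brings in the acrylate only after the hydrogenation.
- Sonogashira coupling of 15 with 3,3-diethoxyprop-1-yne (catalysts as in step 9) gives the alkynyl acetal F3.
- Cyclisation and hydride capture as in step 10, without the acid additive, give the isochromenol acetal F4.
- The oxidation of step 11 gives the quinol acetal F5.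
- The iridium-directed hydrogenation, now without any competing disubstituted alkene, gives the tetrahydro acetal F6.
- Pyridinium p-toluenesulfonate in wet acetone unmasks the aldehyde F7.
- Wittig olefination with commercial Ph3P=CHCO2tBu (toluene, 40 °C) gives the E-configured tert-butyl ester F8.
- CF3CO2H in CH2Cl2 at 0 °C and then HF·pyridine in THF remove the tert-butyl and silyl groups, which rejoins the route at 22.

**Further compounds**

F1 | step 10 | 3-hydroxy-4-(hydroxymethyl)-2-methyl-5-[(3E)-5-oxo-5-[2-(trimethylsilyl)ethoxy]pent-3-en-1-yn-1-yl]phenyl 3,4-bis(TBS-oxy)-2-methoxy-6-methylbenzoate | COc1c(O[Si](C)(C)C(C)(C)C)c(O[Si](C)(C)C(C)(C)C)cc(C)c1C(=O)Oc1cc(C#C/C=C/C(=O)OCC[Si](C)(C)C)c(CO)c(O)c1C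
F2 | step 11 | (7R)-enantiomer of 20 | COc1c(O[Si](C)(C)C(C)(C)C)c(O[Si](C)(C)C(C)(C)C)cc(C)c1C(=O)OC1=CC2=C(COC(/C=C/C(=O)OCC[Si](C)(C)C)=C2)C(=O)[C@]1(C)O
F3 | step 12 | 5-(3,3-diethoxyprop-1-yn-1-yl)-4-formyl-3-hydroxy-2-methylphenyl 3,4-bis(TBS-oxy)-2-methoxy-6-methylbenzoate | COc1c(O[Si](C)(C)C(C)(C)C)c(O[Si](C)(C)C(C)(C)C)cc(C)c1C(=O)Oc1cc(C#CC(OCC)OCC)c(C=O)c(O)c1C
F4 | step 12 | 3-(diethoxymethyl)-8-hydroxy-7-methyl-1H-isochromen-6-yl 3,4-bis(TBS-oxy)-2-methoxy-6-methylbenzoate | COc1c(O[Si](C)(C)C(C)(C)C)c(O[Si](C)(C)C(C)(C)C)cc(C)c1C(=O)Oc1cc2C=C(C(OCC)OCC)OCc2c(O)c1C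
F5 | step 12 | (7S)-3-(diethoxymethyl)-7-hydroxy-7-methyl-8-oxo-7,8-dihydro-1H-isochromen-6-yl 3,4-bis(TBS-oxy)-2-methoxy-6-methylbenzoate | COc1c(O[Si](C)(C)C(C)(C)C)c(O[Si](C)(C)C(C)(C)C)cc(C)c1C(=O)OC1=CC2=C(COC(C(OCC)OCC)=C2)C(=O)[C@@]1(C)O
F6 | step 12 | (6R,7S)-3-(diethoxymethyl)-7-hydroxy-7-methyl-8-oxo-5,6,7,8-tetrahydro-1H-isochromen-6-yl 3,4-bis(TBS-oxy)-2-methoxy-6-methylbenzoate | COc1c(O[Si](C)(C)C(C)(C)C)c(O[Si](C)(C)C(C)(C)C)cc(C)c1C(=O)O[C@@H]1CC2=C(COC(C(OCC)OCC)=C2)C(=O)[C@@]1(C)O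
F7 | step 12 | (6R,7S)-3-formyl-7-hydroxy-7-methyl-8-oxo-5,6,7,8-tetrahydro-1H-isochromen-6-yl 3,4-bis(TBS-oxy)-2-methoxy-6-methylbenzoate | COc1c(O[Si](C)(C)C(C)(C)C)c(O[Si](C)(C)C(C)(C)C)cc(C)c1C(=O)O[C@@H]1CC2=C(COC(C=O)=C2)C(=O)[C@@]1(C)O
F8 | step 12 | (6R,7S)-3-[(1E)-3-tert-butoxy-3-oxoprop-1-en-1-yl]-7-hydroxy-7-methyl-8-oxo-5,6,7,8-tetrahydro-1H-isochromen-6-yl 3,4-bis(TBS-oxy)-2-methoxy-6-methylbenzoate | COc1c(O[Si](C)(C)C(C)(C)C)c(O[Si](C)(C)C(C)(C)C)cc(C)c1C(=O)O[C@@H]1CC2=C(COC(/C=C/C(=O)OC(C)(C)C)=C2)C(=O)[C@@]1(C)O
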